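## Retrosynthetic overview

1. Target 27 ⇐ DDQ cleavage of the C3–O 1-(2-naphthyl)ethyl ether of 26 ⇐ Shi epoxidation of the prenyl group ⇐ one double angeloylation of diol 23; ring oxirane C1–C6 ⇐ hydroxyl-directed epoxidation of cyclohexenol 21 ⇐ Luche reduction of enone 20.
2. Enone 20 ⇐ one-flask (3+3) annulation of allylsilane–acetal 10 with the siloxy-enol-ether acetal 17. C3–C4 forms by anti-SE2′ attack of the allylsilane on a 2-siloxyallyl (oxocarbenium) cation, C6–C1 by intramolecular Mukaiyama aldol closure, followed by loss of ethanol.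
3. Enabling feature: C4 carries a 1,1-disubstituted alkene (C=CH2) two bonds from the C3 oxygen (homoallylic ether, the retron of an allylsilane). C2 is an oxygenated carbon flanked by C1 and C3 (2-oxyallyl retron). The C1(Me)–C6 oxirane next to C2–O is the retron of a 2-methylcyclohex-2-enone.
4. Stereocontrol: the bought centre of 1-(naphthalen-2-yl)ethanol (acetal auxiliary, later the C3–O protecting group) sets C3. C4 (SE2′ topology), C2 (Luche) and C1/C6 (directed epoxidation) are relayed from it. The side-chain carbinol is set by CBS reduction and the side-chain oxirane by Shi epoxidation.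
5. Ring order: cyclohexenone (step 9) → ring oxirane (step 11) → side-chain oxirane (step 14).

Key step: step 9

Remark: ring positions are numbered as in the 7-oxabicyclo[4.1.0]heptane core of the target (C1 = C–CH3, C2 = C–O-angelate, C3 = C–OH, C4 = carbon bearing the side chain, C5 = CH2, C6 = oxirane CH); the acetal carbon of 15–17 is an epimer mixture, which is of no consequence because it becomes planar in step 9.

## Route

Step 1
Reactants: 1 4-methylpent-3-enoic acid
Product: 3 N-methoxy-N,4-dimethylpent-3-enamide, via acyl imidazole 2 (not isolated)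
Conditions: CDI, CH2Cl2, 0 °C → rt; then MeNHOMe·HCl, rt
Reagents that add atoms: N,O-dimethylhydroxylamine hydrochloride, CNOC.Cl
Why: Weinreb amide formation through the acyl imidazole, a neutral activation that should leave the β,γ-alkene out of conjugation; no stereocentre is formed.

Step 2
Reactants: 3 N-methoxy-N,4-dimethylpent-3-enamide; 4 4,4-diethoxybut-1-yne
Product: 6 1,1-diethoxy-8-methylnon-7-en-3-yn-5-one, via lithium acetylide 5 (not isolated)
Conditions: 4, n-BuLi, THF, −78 °C; then 3, −78 → −30 °C; cold aq. NH4Cl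
Reagents that add atoms: none
Why: Weinreb ketone synthesis: the acetylide adds once because the chelated tetrahedral adduct survives until the cold quench, which should also keep the skipped enone from conjugating.

Step 3
Reactants: 6 1,1-diethoxy-8-methylnon-7-en-3-yn-5-one
Product: 7 (5S)-1,1-diethoxy-8-methylnon-7-en-3-yn-5-ol
Conditions: (S)-Me-CBS (0.2 equiv), catecholborane, toluene, −78 °C; MeOH, then aq. NaOH wash
Reagents that add atoms: none
Why: Corey–Bakshi–Shibata reduction in which the slim alkynyl group acts as the small and the CH2 chain as the large substituent, so that the (S)-catalyst should give the (S)-carbinol, while catecholborane at −78 °C leaves the alkene alone.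

Step 4
Reactants: 7 (5S)-1,1-diethoxy-8-methylnon-7-en-3-yn-5-ol
Product: 9 (3Z,5S)-1,1-diethoxy-8-methyl-4-[(trimethylsilyl)methyl]nona-3,7-dien-5-ol, via alkenylmagnesium alkoxide 8 (not isolated)
Conditions: Me3SiCH2MgCl (4 equiv), CuI (0.2 equiv), Et2O–toluene, rt → 60 °C; aq. NH4Cl
Reagents that add atoms: (trimethylsilyl)methylmagnesium chloride, C[Si](C)(C)C[Mg]Cl
Why: Copper-catalysed anti-carbomagnesiation of the propargylic alkoxide: CH2SiMe3 is delivered to the alkyne carbon next to the carbinol and magnesium to the distal carbon within a five-membered chelate, so that protonation should give the Z-allylsilane (CH2Si cis to the acetal chain).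

Step 5
Reactants: 9 (3Z,5S)-1,1-diethoxy-8-methyl-4-[(trimethylsilyl)methyl]nona-3,7-dien-5-ol
Product: 10 tert-butyl{[(3Z,5S)-1,1-diethoxy-8-methyl-4-[(trimethylsilyl)methyl]nona-3,7-dien-5-yl]oxy}dimethylsilane
Conditions: TBSCl, imidazole, DMF, rt
Reagents that add atoms: tert-butyldimethylsilyl chloride, CC(C)(C)[Si](C)(C)Cl
Why: Standard silylation of the secondary allylic alcohol, which masks the side-chain oxygen through the Lewis-acid step.

Step 6
Reactants: 11 2,2-diethoxy-1-(piperidin-1-yl)ethan-1-one
Product: 12 1,1-diethoxybutan-2-one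
Conditions: EtMgBr, THF, 0 °C; aq. NH4Cl
Reagents that add atoms: ethylmagnesium bromide, CC[Mg]Br
Why: Grignard acylation with a tertiary amide: the magnesium hemiaminal is stable until work-up, so that addition should stop at the α-keto acetal.

Step 7
Reactants: 12 1,1-diethoxybutan-2-one; 13 1-(naphthalen-2-yl)ethan-1-ol (the enantiomer that delivers the (5S,6R)-enone in step 9)
Product: 15 1-ethoxy-1-[1-(naphthalen-2-yl)ethoxy]butan-2-one (acetal epimers), via chloro ether 14 (not isolated)
Conditions: AcCl, I2 (cat.), 50 °C, evaporate; then 13, i-Pr2NEt, CH2Cl2, 0 °C → rt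
Reagents that add atoms: none
Why: Acetal-to-chloro-ether exchange with acetyl chloride followed by base-mediated etherification of the chiral secondary alcohol should give the mixed acetal without exposing the benzylic alcohol to acid, its carbinol centre being untouched.

Step 8
Reactants: 15 1-ethoxy-1-[1-(naphthalen-2-yl)ethoxy]butan-2-one
Product: 17 triethyl{[(2Z)-1-ethoxy-1-[1-(naphthalen-2-yl)ethoxy]but-2-en-2-yl]oxy}silane, via sodium enolate 16 (not isolated)
Conditions: NaHMDS, THF, −78 °C; then Et3SiCl
Reagents that add atoms: chlorotriethylsilane, CC[Si](Cl)(CC)CC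
Why: Kinetic deprotonation at the ethyl CH2 (the only accessible acidic site) and O-silylation of the sodium enolate should give the Z-silyl enol ether, whose geometry is of no consequence later.

Step 9
Reactants: 10 tert-butyl{[(3Z,5S)-1,1-diethoxy-8-methyl-4-[(trimethylsilyl)methyl]nona-3,7-dien-5-yl]oxy}dimethylsilane; 17 triethyl{[(2Z)-1-ethoxy-1-[1-(naphthalen-2-yl)ethoxy]but-2-en-2-yl]oxy}silane
Product: 20 (5S,6R)-5-[(3S)-3-[(tert-butyldimethylsilyl)oxy]-6-methylhepta-1,5-dien-2-yl]-2-methyl-6-[1-(naphthalen-2-yl)ethoxy]cyclohex-2-en-1-one (side chain and ether cis), via open-chain allylation adduct 18 (not isolated), via 3-ethoxycyclohexanone 19 (not isolated)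
Conditions: 10 (1 equiv), 17 (1.3 equiv), CH2Cl2, −78 °C; TMSOTf (0.2 equiv) added slowly, −78 → −30 °C; then DBU, −30 → 0 °C
Reagents that add atoms: none
Why: Proposed new method: TMSOTf ionises the enol-ether-conjugated mixed acetal of 17 with loss of the small ethoxy group to a 1-alkoxy-2-siloxyallyl cation, which is attacked at its oxocarbenium terminus by the γ-carbon of allylsilane 10 (anti-SE2′; loss of Me3Si+ creates the exocyclic C=CH2 and returns the catalyst), after which the diethyl acetal of 18 ionises and is captured by the now tethered silyl enol ether in a 6-(enolendo)-exo-trig Mukaiyama aldol closure, and DBU removes ethanol from 19 (E1cB) to unveil the enone. The closest known reaction types are the Hosomi–Sakurai allylation of acetals, the silyl-triflate-catalysed Mukaiyama aldol addition of silyl enol ethers to acetals, and the stepwise [4+3] cycloadditions of 2-siloxyallyl cations generated from α-keto-acetal enol ethers, of which this is the allylsilane-terminated (3+3) counterpart. The carbocycle is closed by C–C bond formation between the enol ether carbon (future C1) and the oxocarbenium carbon (future C6); should the aldol bond form first intermolecularly, the ring would close by a 6-exo-trig allylsilane attack, and both orders converge on 19. C3 is set by the auxiliary, because in the E-oxocarbenium ion the carbinol C–H of the 1-(2-naphthyl)ethyl group eclipses the C=O+ bond and the allylsilane should enter anti to the naphthyl group, and C4 follows from the open antiperiplanar SE2′ transition state in which the ketone arm of the electrophile lies over the vinylic hydrogen and not over the CH2 chain, which gives the syn (ring-cis) relationship; the centres formed at C1 and C6 in the aldol are deleted by the elimination. The step needs cross- over homo-coupling and attack at the alkoxy-bearing terminus of the cation: the first should be secured by the faster ionisation of the conjugated acetal and by the higher nucleophilicity of the 2-substituted allylsilane compared with the deactivated enol ether, the second by the oxocarbenium character of that terminus.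

Step 10
Reactants: 20 (5S,6R)-enone
Product: 21 (1S,5S,6R)-5-[(3S)-3-[(tert-butyldimethylsilyl)oxy]-6-methylhepta-1,5-dien-2-yl]-2-methyl-6-[1-(naphthalen-2-yl)ethoxy]cyclohex-2-en-1-ol (all-cis)
Conditions: NaBH4, CeCl3·7H2O, MeOH, −78 °C
Reagents that add atoms: none
Why: Luche 1,2-reduction: hydride should add to the carbonyl face opposite the C3 alkoxy group and the C4 side chain (both on the same face), which places the new C2 hydroxyl cis to both.

Step 11
Reactants: 21 all-cis cyclohexenol
Product: 22 (1R,2R,3R,4S,6S)-4-[(3S)-3-[(tert-butyldimethylsilyl)oxy]-6-methylhepta-1,5-dien-2-yl]-1-methyl-3-[1-(naphthalen-2-yl)ethoxy]-7-oxabicyclo[4.1.0]heptan-2-ol (oxirane cis to OH)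
Conditions: VO(acac)2 (cat.), t-BuOOH, CH2Cl2, 0 °C → rt
Reagents that add atoms: tert-butyl hydroperoxide, CC(C)(C)OO
Why: Vanadium-catalysed hydroxyl-directed epoxidation should deliver oxygen to the ring alkene on the face of the C2 hydroxyl and is selective for the allylic-alcohol alkene over the unactivated prenyl and 1,1-disubstituted alkenes.

Step 12
Reactants: 22 epoxy alcohol
Product: 23 (1R,2R,3R,4S,6S)-4-[(3S)-3-hydroxy-6-methylhepta-1,5-dien-2-yl]-1-methyl-3-[1-(naphthalen-2-yl)ethoxy]-7-oxabicyclo[4.1.0]heptan-2-ol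
Conditions: TBAF, THF, 0 °C → rt
Reagents that add atoms: none
Why: Fluoride cleaves the silyl ether; the cis epoxy alcohol should not undergo Payne rearrangement because its alkoxide cannot reach the backside of the oxirane.

Step 13
Reactants: 23 diol
Product: 25 bis-angelate (1S,2R,3R,4S,6S)-4-[(3S)-3-(angeloyloxy)-6-methylhepta-1,5-dien-2-yl]-1-methyl-3-[1-(naphthalen-2-yl)ethoxy]-7-oxabicyclo[4.1.0]heptan-2-yl (2Z)-2-methylbut-2-enoate, via dilithium dialkoxide 24 (not isolated)
Conditions: LiHMDS (2.3 equiv), THF, −40 °C; then angelic anhydride (3 equiv), −40 → 0 °C; aq. NH4Cl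
Reagents that add atoms: angelic anhydride, C/C=C(/C)C(=O)OC(=O)/C(C)=C\C
Why: O-acylation of the two lithium alkoxides with angelic anhydride at low temperature, without a nucleophilic catalyst, should install both esters with retention of the Z-alkene geometry, the only other oxygen (C3) being masked as the ether.

Step 14
Reactants: 25 bis-angelate
Product: 26 target C3–O 1-(naphthalen-2-yl)ethyl ether, with the (R)-3,3-dimethyloxiran-2-yl group in the side chain
Conditions: D-fructose-derived Shi ketone (0.3 equiv), Oxone, K2CO3, Bu4NHSO4, MeCN–DMM–aq. buffer (pH 10.5), 0 °C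
Reagents that add atoms: potassium peroxymonosulfate (Oxone), [K+].[O-]S(=O)(=O)OO
Why: Shi epoxidation: the chiral dioxirane selects the electron-rich trisubstituted alkene over the 1,1-disubstituted and enoate alkenes and, through the spiro transition state, the D-fructose-derived ketone should give the (R)-oxirane.

Step 15
Reactants: 26 naphthylethyl ether of the target
Product: 27 target, (1S,2R,3R,4S,6S)-4-{(3S)-3-(angeloyloxy)-4-[(2R)-3,3-dimethyloxiran-2-yl]but-1-en-2-yl}-3-hydroxy-1-methyl-7-oxabicyclo[4.1.0]heptan-2-yl (2Z)-2-methylbut-2-enoate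
Conditions: DDQ, CH2Cl2–pH 7 phosphate buffer, 0 °C → rt
Reagents that add atoms: none
Why: DDQ oxidises the electron-rich secondary naphthylmethyl ether by benzylic hydride abstraction and the oxocarbenium ion is hydrolysed under buffered neutral conditions, which should free the C3 hydroxyl without acyl migration or oxirane opening.

## Compound list

1 | 4-methylpent-3-enoic acid | CC(C)=CCC(=O)O | starting material
2 | 1-(4-methylpent-3-enoyl)-1H-imidazole | CC(C)=CCC(=O)n1ccnc1 | intermediate (not isolated)
3 | N-methoxy-N,4-dimethylpent-3-enamide | CC(C)=CCC(=O)N(C)OC | intermediate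
4 | 4,4-diethoxybut-1-yne | C#CCC(OCC)OCC | starting material
5 | lithium 4,4-diethoxybut-1-yn-1-ide | [Li]C#CCC(OCC)OCC | intermediate (not isolated)
6 | 1,1-diethoxy-8-methylnon-7-en-3-yn-5-one | CCOC(OCC)CC#CC(=O)CC=C(C)C | intermediate
7 | (5S)-1,1-diethoxy-8-methylnon-7-en-3-yn-5-ol | CCOC(OCC)CC#C[C@H](CC=C(C)C)O | intermediate
8 | cyclic alkenylmagnesium alkoxide (five-membered C–Mg–O chelate formed by anti addition of CH2SiMe3 and Mg to 7) | C[Si](C)(C)CC1=C(CC(OCC)OCC)[Mg]O[C@H]1CC=C(C)C | intermediate (not isolated)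
9 | (3Z,5S)-1,1-diethoxy-8-methyl-4-[(trimethylsilyl)methyl]nona-3,7-dien-5-ol | C[Si](C)(C)C/C(=C\CC(OCC)OCC)[C@H](CC=C(C)C)O | intermediate
10 | tert-butyl{[(3Z,5S)-1,1-diethoxy-8-methyl-4-[(trimethylsilyl)methyl]nona-3,7-dien-5-yl]oxy}dimethylsilane | C[Si](C)(C)C/C(=C\CC(OCC)OCC)[C@H](CC=C(C)C)O[Si](C)(C)C(C)(C)C | intermediate
11 | 2,2-diethoxy-1-(piperidin-1-yl)ethan-1-one | CCOC(OCC)C(=O)N1CCCCC1 | starting material
12 | 1,1-diethoxybutan-2-one | CCC(=O)C(OCC)OCC | intermediate
13 | 1-(naphthalen-2-yl)ethan-1-ol (one enantiomer; auxiliary stereocentre left unspecified in the SMILES, here and in the compounds that carry it) | CC(O)c1ccc2ccccc2c1 | starting material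
14 | 1-chloro-1-ethoxybutan-2-one (racemic) | CCC(=O)C(Cl)OCC | intermediate (not isolated)
15 | 1-ethoxy-1-[1-(naphthalen-2-yl)ethoxy]butan-2-one (acetal epimers) | CCC(=O)C(OCC)OC(C)c1ccc2ccccc2c1 | intermediate
16 | sodium (Z)-enolate of 15 | C/C=C(\[O-])C(OCC)OC(C)c1ccc2ccccc2c1.[Na+] | intermediate (not isolated)
17 | triethyl{[(2Z)-1-ethoxy-1-[1-(naphthalen-2-yl)ethoxy]but-2-en-2-yl]oxy}silane | C/C=C(\O[Si](CC)(CC)CC)C(OCC)OC(C)c1ccc2ccccc2c1 | intermediate
18 | open-chain allylation adduct (C3–C4 bond formed; Z-silyl enol ether and diethyl acetal still present) | C=C([C@H](CC=C(C)C)O[Si](C)(C)C(C)(C)C)[C@H](CC(OCC)OCC)[C@@H](OC(C)c1ccc2ccccc2c1)C(/O[Si](CC)(CC)CC)=C/C | intermediate (not isolated)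
19 | 3-ethoxy-2-methylcyclohexanone carrying the cis C5 side chain and C6 ether (epimers at the ethoxy- and methyl-bearing carbons) | C=C([C@H](CC=C(C)C)O[Si](C)(C)C(C)(C)C)[C@@H]1CC(OCC)C(C)C(=O)[C@@H]1OC(C)c1ccc2ccccc2c1 | intermediate (not isolated)
20 | (5S,6R)-5-[(3S)-3-[(tert-butyldimethylsilyl)oxy]-6-methylhepta-1,5-dien-2-yl]-2-methyl-6-[1-(naphthalen-2-yl)ethoxy]cyclohex-2-en-1-one | C=C([C@H](CC=C(C)C)O[Si](C)(C)C(C)(C)C)[C@@H]1CC=C(C)C(=O)[C@@H]1OC(C)c1ccc2ccccc2c1 | intermediate
21 | (1S,5S,6R)-cyclohex-2-en-1-ol from 20 (OH, ether and side chain all cis) | C=C([C@H](CC=C(C)C)O[Si](C)(C)C(C)(C)C)[C@@H]1CC=C(C)[C@H](O)[C@@H]1OC(C)c1ccc2ccccc2c1 | intermediate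
22 | (1R,2R,3R,4S,6S)-4-[(3S)-3-[(tert-butyldimethylsilyl)oxy]-6-methylhepta-1,5-dien-2-yl]-1-methyl-3-[1-(naphthalen-2-yl)ethoxy]-7-oxabicyclo[4.1.0]heptan-2-ol | C=C([C@H](CC=C(C)C)O[Si](C)(C)C(C)(C)C)[C@@H]1C[C@@H]2O[C@]2(C)[C@H](O)[C@@H]1OC(C)c1ccc2ccccc2c1 | intermediate
23 | (1R,2R,3R,4S,6S)-4-[(3S)-3-hydroxy-6-methylhepta-1,5-dien-2-yl]-1-methyl-3-[1-(naphthalen-2-yl)ethoxy]-7-oxabicyclo[4.1.0]heptan-2-ol | C=C([C@H](CC=C(C)C)O)[C@@H]1C[C@@H]2O[C@]2(C)[C@H](O)[C@@H]1OC(C)c1ccc2ccccc2c1 | intermediate
24 | dilithium dialkoxide of 23 | C=C([C@H](CC=C(C)C)[O-])[C@@H]1C[C@@H]2O[C@]2(C)[C@H]([O-])[C@@H]1OC(C)c1ccc2ccccc2c1.[Li+].[Li+] | intermediate (not isolated)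
25 | bis-angelate of 23 (esters at C2–O and at the side-chain carbinol) | C=C([C@H](CC=C(C)C)OC(=O)/C(C)=C\C)[C@@H]1C[C@@H]2O[C@]2(C)[C@H](OC(=O)/C(C)=C\C)[C@@H]1OC(C)c1ccc2ccccc2c1 | intermediate
26 | C3–O 1-(naphthalen-2-yl)ethyl ether of the target (side-chain (R)-oxirane in place) | C=C([C@H](C[C@H]1OC1(C)C)OC(=O)/C(C)=C\C)[C@@H]1C[C@@H]2O[C@]2(C)[C@H](OC(=O)/C(C)=C\C)[C@@H]1OC(C)c1ccc2ccccc2c1 | intermediate
27 | CNP0296086.3, (1S,2R,3R,4S,6S)-4-{(3S)-3-(angeloyloxy)-4-[(2R)-3,3-dimethyloxiran-2-yl]but-1-en-2-yl}-3-hydroxy-1-methyl-7-oxabicyclo[4.1.0]heptan-2-yl (2Z)-2-methylbut-2-enoate | C=C([C@H](C[C@H]1OC1(C)C)OC(=O)/C(C)=C\C)[C@@H]1C[C@@H]2O[C@]2(C)[C@H](OC(=O)/C(C)=C\C)[C@@H]1O | target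

## Step count and risks

Total step count: 15. Longest linear sequence: 12 steps (steps 1–5 and 9–15, from acid 1); the second branch (steps 6–8) joins at step 9.

Steps most likely to fail:

1. Step 9 (Proposed new method). The process at risk is the partition of the cations: either bifunctional partner may couple with itself, the β-silyl cation may be captured by the enol ether (five-ring annulation) instead of losing silicon, the auxiliary may give poor facial selectivity, or the centre next to the ketone may epimerise during the base-induced elimination. The fallback makes the two bonds in the reverse order, in separate flasks, by known reactions. Setting out from 10, the diethyl acetal is hydrolysed (LiBF4, wet MeCN) to the aldehyde (3Z,5S)-5-[(tert-butyldimethylsilyl)oxy]-8-methyl-4-[(trimethylsilyl)methyl]nona-3,7-dienal F1. The sodium enolate 16 is added to it in THF at −78 °C, conditions under which allylsilane and acetal are inert, to give the open-chain aldol adduct F2. SnCl4 in CH2Cl2 at −78 °C then ionises the mixed acetal and the tethered allylsilane closes the six-membered ring in an intramolecular Hosomi–Sakurai reaction to the 3-hydroxycyclohexanone F3, with the auxiliary enantiomer chosen for this product. Acid-catalysed dehydration (TsOH, benzene, 50 °C) comes back to the route at 20.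

2. Step 4. The process at risk is the carbometalation itself: the internal, secondary propargylic alkoxide may react sluggishly, deprotonation at the propargylic CH2 may lead to allene formation, or the regiochemistry of addition may erode. The fallback replaces carbometalation by hydrometalation and cross-coupling. Setting out from 7, hydroxyl-directed ruthenium-catalysed trans-hydrostannation ([Cp*RuCl]4, Bu3SnH, CH2Cl2) places tin on the alkyne carbon next to the carbinol and gives the alkenylstannane F4. Iododestannylation (I2, CH2Cl2, 0 °C) gives the alkenyl iodide F5 with retention. Palladium-catalysed Kumada coupling with Me3SiCH2MgCl (Pd(PPh3)4, THF) comes back to the route at 9.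

3. Step 13. The process at risk is incomplete acylation of the hindered C2 alkoxide and isomerisation of the Z-enoate to the tiglate under basic conditions. The fallback builds the Z-alkenes on the molecule instead of transferring them. Setting out from 23, both hydroxyls are esterified with 2-[bis(2,2,2-trifluoroethoxy)phosphoryl]propanoic acid (DIC, DMAP, CH2Cl2) to the bis(phosphonopropanoate) F6. A double Still–Gennari olefination with acetaldehyde (KHMDS, 18-crown-6, THF, −78 °C) should form both (Z)-2-methylbut-2-enoates and comes back to the route at 25.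

Further compounds
F1 | step 9 | (3Z,5S)-5-[(tert-butyldimethylsilyl)oxy]-8-methyl-4-[(trimethylsilyl)methyl]nona-3,7-dienal | C[Si](C)(C)C/C(=C\CC=O)[C@H](CC=C(C)C)O[Si](C)(C)C(C)(C)C
F2 | step 9 | open-chain aldol adduct of enolate 16 and F1 (epimers at the new carbinol and methyl-bearing carbons) | C[Si](C)(C)C/C(=C\CC(O)C(C)C(=O)C(OCC)OC(C)c1ccc2ccccc2c1)[C@H](CC=C(C)C)O[Si](C)(C)C(C)(C)C
F3 | step 9 | 3-hydroxy-2-methylcyclohexanone with the cis C5 side chain and C6 ether (epimers at the hydroxy- and methyl-bearing carbons) | C=C([C@H](CC=C(C)C)O[Si](C)(C)C(C)(C)C)[C@@H]1CC(O)C(C)C(=O)[C@@H]1OC(C)c1ccc2ccccc2c1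
F4 | step 4 | (3Z,5S)-1,1-diethoxy-8-methyl-4-(tributylstannyl)nona-3,7-dien-5-ol | CCCC[Sn](CCCC)(CCCC)/C(=C\CC(OCC)OCC)[C@H](CC=C(C)C)O
F5 | step 4 | (3Z,5S)-1,1-diethoxy-4-iodo-8-methylnona-3,7-dien-5-ol | I/C(=C\CC(OCC)OCC)[C@H](CC=C(C)C)O
F6 | step 13 | bis{2-[bis(2,2,2-trifluoroethoxy)phosphoryl]propanoate} of diol 23 | C=C([C@H](CC=C(C)C)OC(=O)C(C)P(=O)(OCC(F)(F)F)OCC(F)(F)F)[C@@H]1C[C@@H]2O[C@]2(C)[C@H](OC(=O)C(C)P(=O)(OCC(F)(F)F)OCC(F)(F)F)[C@@H]1OC(C)c1ccc2ccccc2c1
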